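## Analysis of the target

The target 19 is a flavone: benzene ring A is fused to the 4-pyranone ring C (O1, C2, C3, C4, C4a, C8a), and aryl ring B sits on C2. Ring A carries a free hydroxyl on C5, hydrogen-bonded to the C4 carbonyl, and a methoxy group on C7. Ring B is oxygenated on four adjacent carbons: hydroxyl on C2', methoxy on C3' and C4', hydroxyl on C5'; only C6' bears hydrogen. There are no stereocentres, so the problem is purely one of regiochemistry: three phenols and three methyl ethers must end up on the right oxygens. Ring B is a 2,3-dimethoxyhydroquinone that oxidises to the quinone in air once deprotonated, and the pyranone is a conjugate acceptor at C2 that hard nucleophiles can open. A late selective demethylation is not an option, because no reagent distinguishes the 2'- and 5'-oxygens from the 3'- and 4'-oxygens. The strategy rests on the local mirror symmetry of C2'–C5': hydroxyl, methoxy, methoxy, hydroxyl is the oxygen pattern of a 3,4-dimethoxyfuran with a silyloxy group on its C2 and its ring oxygen on C5. That leaves C1' and C6' to come from an ethynyl group on C2 of the chromone.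

## Retrosynthetic reasoning

Target 19 is traced back to its 5-O-benzyl ether 18 and from there to the 2'-O-silyl ether 17. The benzyl group is needed earlier: it makes the two phenols of the acetophenone different, so that only one can close ring C, and it removes the acidic chelated hydroxyl before the metalation. The silyl group is not a protecting group added on purpose; it is what the ring-forming step leaves on O2'. Both come off under mild, non-basic conditions that spare the hydroquinone.

In 17 the bonds C1'–C2' and C5'–C6' are cut. This takes ring B apart into silyloxyfuran 6 (C2' to C5' with all four oxygens) and ethynylchromone 15 (C1' and C6'), by way of the oxabicyclic adduct 16. Cutting here, and not at the C2–C1' biaryl-type bond, means ring B is built rather than bought: the four oxygens arrive already sorted into two methyl ethers, one silyl ether and one free phenol. The forward reaction has to add the furan across the alkyne and not across C2=C3 of the pyranone, and the oxygen bridge then has to open with aromatisation. The orientation of the addition does not matter, since both regioisomeric silyl ethers give 18.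

Ethynylchromone 15 is traced to its C-silyl derivative 14, and 14 is cut at the C2–C(sp) bond into iodide 12 and alkyne 13 (Sonogashira coupling). Iodide 12 comes from the 2-unsubstituted chromone 10 by C2 zincation (diarylzinc 11) and iodination. This puts the alkyne on a finished chromone and avoids carrying an activated alkyne through a ring C closure.

Chromone 10 is opened at O1–C2 and at the C2–C3 bond to the one-carbon donor: it comes from monobenzyl acetophenone 8 by way of enaminone 9. Acetophenone 8 is the monoether of the symmetric diol 7, so the benzylation has no regiochemical issue.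

Silyloxyfuran 6 is the silyl dienol ether of butenolide 5. Butenolide 5 is the O-methyl ether of tetronic acid 4, and 4 is cut at the C3–C4 bond (intramolecular Claisen closure) to the acyloxy ester 3, itself the ester of glycolate 1 and acid chloride 2. The lactone ring thus supplies C2'–C5', and the methoxy group on C3' is already present in 2.

## Alternatives that were turned down

Alternative 1: Ring C is cut at C4–C4a. The precursor is the aryloxyacrylic acid A2 (from conjugate addition of the ring A phenol to the ring B arylpropiolate), and the forward key step is an intramolecular Friedel–Crafts acylation in a strongly dehydrating acid medium, giving the hexamethyl ether A1.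
- For: the aryloxy ring is symmetric and strongly activated, so the closure is regiochemically unambiguous; the sequence is short and convergent; the ring closure is far better precedented than the cycloaddition chosen here.
- Against: A1 carries six methyl ethers, and the target needs three of them cleaved (O5, O2', O5') and three kept (O7, O3', O4'). O5 can be freed by chelation to the C4 carbonyl, but nothing separates O2' and O5' from O3' and O4'. Switching ring B to benzyl ethers does not rescue it, because benzyl ethers would not survive the hot acid of the closure.
- Comparison: Alternative 1 is stronger on step count and on the certainty of its key step. The chosen route offers in its place a ring B whose oxygens are differentiated from the first intermediate on.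

Alternative 2: Three bonds of ring C are cut at once (O1–C8a, C4a–C4, O1–C2). The partners are the aryne released from silyl triflate A5 and the arylpropiolic acid A4. In the forward step the carboxylate adds to the aryne, the aryl anion takes over the carboxyl carbon to give an o-hydroxyaryl ynone, and the phenoxide closes onto the ynone to give A3.
- For: three bonds form in one flask; the carboxylate should add at the aryne carbon remote from the flanking methoxy group, which places the ring A oxygens correctly; benzyl ethers on ring B solve the 2'/5' problem. In bonds formed per step it is stronger than the chosen route.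
- Against: ring A arrives as the 5,7-dimethyl ether, so a selective O5 demethylation is still needed next to a ring B with four oxygens. A4 presupposes a finished, differentially protected tetraoxygenated ring B, so the hardest part of the target is moved into a multistep starting material rather than solved. A5 is a multistep compound as well. The aryl anion can be protonated before acyl transfer (giving only the aryl ester), and the product phenoxide can consume a second aryne.
- Comparison: both key steps carry risk, but the chosen route spends its risk on making ring B itself from a six-carbon lactone, with a robust cross-coupling to join the halves.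

Alternative 3: Ring B is cut into a four-carbon squarate unit (C2'–C5', from A8) and a two-carbon alkenyl unit (C6', C1'). Heating the alkenylhydroxycyclobutenone A7 opens it to a dienylketene, the ketene carbon bonds to the chromone-bearing alkene carbon, and tautomerisation gives the free hydroquinone A6, which is identical with compound 18 of the route.
- For: it uses the same symmetry of ring B; the thermal ring expansion is well established and fixes the regiochemistry; it gives 18 without a silyl group, saving one deprotection. On precedent for the ring-forming step it is stronger than the chosen route.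
- Against: A7 requires adding a 2-(chromon-2-yl)vinyl nucleophile to A8. An alkenyl organometallic strong enough to add to the squarate cannot coexist with the chromone carbonyl and its C2 acceptor site. The alkenyl group would therefore have to be brought in masked, with the chromone attached or built afterwards on the fragile hydroxycyclobutenone, which adds steps and puts sensitive intermediates in the main line.
- Comparison: the chosen route joins its halves through the stable compounds 12 and 15 and a Sonogashira coupling. The price is a key step whose dienophile class is not yet demonstrated.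

Key step: step 10

Remark on the chemistry: compounds 16 and 17 are drawn for the orientation in which the silyloxy-bearing furan carbon bonds to the inner alkyne carbon (expected from the polarisation of both partners); the opposite orientation would put the silyl group on O5' and converges on 18 in step 11.

## Route

Step 1
Reactants: 1 methyl glycolate; 2 methoxyacetyl chloride
Product: 3 methyl 2-[(methoxyacetyl)oxy]acetate
Conditions: pyridine, CH2Cl2, 0 to 25 °C
Reagents that add atoms: none
Why: O-Acylation of a primary alcohol by an acid chloride with an amine base; no competing nucleophile is present.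

Step 2
Reactants: 3 methyl 2-[(methoxyacetyl)oxy]acetate
Product: 4 4-hydroxy-3-methoxyfuran-2(5H)-one (3-methoxytetronic acid)
Conditions: LiN(SiMe3)2 (2.2 equiv), THF, −78 to 0 °C; then aq. HCl
Reagents that add atoms: none
Why: Intramolecular Claisen (Dieckmann-type) condensation: the enolate of the methoxyacetyl unit attacks the methyl ester carbonyl in a 5-exo-trig closure, methoxide leaves, and deprotonation of the tetronic acid by the second equivalent of base drives the reaction; this closure of alkoxyacetyl esters of α-hydroxy esters to 3-alkoxytetronic acids is established.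

Step 3
Reactants: 4 4-hydroxy-3-methoxyfuran-2(5H)-one
Product: 5 3,4-dimethoxyfuran-2(5H)-one
Conditions: Me2SO4, K2CO3, acetone, reflux
Reagents that add atoms: dimethyl sulfate, COS(=O)(=O)OC
Why: O-Alkylation of the tetronate anion (a vinylogous carboxylate) by a hard methylating agent at O4; C3 already carries the methoxy group, so C-methylation would need a quaternary centre and is disfavoured.

Step 4
Reactants: 5 3,4-dimethoxyfuran-2(5H)-one
Product: 6 tert-butyl[(3,4-dimethoxyfuran-2-yl)oxy]dimethylsilane
Conditions: t-BuMe2SiOTf, Et3N, CH2Cl2, 0 °C; used without chromatography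
Reagents that add atoms: tert-butyldimethylsilyl trifluoromethanesulfonate, CC(C)(C)[Si](C)(C)OS(=O)(=O)C(F)(F)F
Why: Soft enolisation: the silyl triflate activates the lactone carbonyl and the amine removes a C5 proton, giving the aromatic 2-silyloxyfuran; this is the standard preparation of silyloxyfurans from butenolides, including 4-alkoxybutenolides.

Step 5
Reactants: 7 1-(2,6-dihydroxy-4-methoxyphenyl)ethan-1-one
Product: 8 1-[2-(benzyloxy)-6-hydroxy-4-methoxyphenyl]ethan-1-one
Conditions: BnBr (1.05 equiv), K2CO3, acetone, reflux
Reagents that add atoms: benzyl bromide, BrCc1ccccc1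
Why: Williamson etherification; the two phenols are equivalent, and after the first benzylation the remaining hydroxyl is held in a hydrogen bond to the ketone and is much less nucleophilic, so one equivalent of halide should stop at the monoether.

Step 6
Reactants: 8 1-[2-(benzyloxy)-6-hydroxy-4-methoxyphenyl]ethan-1-one
Product: 10 5-(benzyloxy)-7-methoxy-4H-chromen-4-one, via enaminone 9 (not isolated)
Conditions: Me2NCH(OMe)2, PhMe, 100 °C; then conc. HCl, CH2Cl2, 25 to 40 °C
Reagents that add atoms: N,N-dimethylformamide dimethyl acetal, COC(OC)N(C)C
Why: Condensation of the acetyl methyl group with the amide acetal gives the enaminone; acid then promotes 6-endo-trig addition of the free phenol to the enamine carbon and loss of dimethylamine, the standard synthesis of 2,3-unsubstituted chromones, and the benzyl ether tolerates HCl at this temperature.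

Step 7
Reactants: 10 5-(benzyloxy)-7-methoxy-4H-chromen-4-one
Product: 12 5-(benzyloxy)-2-iodo-7-methoxy-4H-chromen-4-one, via diarylzinc 11 (not isolated)
Conditions: Zn(tmp)2·2MgCl2·2LiCl (0.6 equiv; tmp = 2,2,6,6-tetramethylpiperidide), THF, −30 °C; then I2, THF, −30 to 25 °C
Reagents that add atoms: iodine, II; Zn(tmp)2·2MgCl2·2LiCl, CC1(C)CCCC(C)(C)N1[Zn]N1C(C)(C)CCCC1(C)C.[Mg+2].[Mg+2].[Li+].[Li+].[Cl-].[Cl-].[Cl-].[Cl-].[Cl-].[Cl-] (supplies the zinc of 11 only)
Why: Deprotonation by a hindered zinc amide assisted by the magnesium salt, which binds the C4 carbonyl (chelated by O5) and raises the acidity of C2–H next to the ring oxygen; the covalent C–Zn bond tolerates the pyranone, and iodinolysis gives the 2-iodide (metalation–iodination of chromones with zinc amide bases is known).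

Step 8
Reactants: 12 5-(benzyloxy)-2-iodo-7-methoxy-4H-chromen-4-one; 13 ethynyl(trimethyl)silane
Product: 14 5-(benzyloxy)-7-methoxy-2-[(trimethylsilyl)ethynyl]-4H-chromen-4-one
Conditions: PdCl2(PPh3)2 (cat.), CuI (cat.), Et3N, THF, 25 °C
Reagents that add atoms: none
Why: Sonogashira coupling; the C2–I bond of this vinylogous acyl iodide undergoes oxidative addition readily, and a tertiary amine is used as base so that no amine substitutes at C2.

Step 9
Reactants: 14 5-(benzyloxy)-7-methoxy-2-[(trimethylsilyl)ethynyl]-4H-chromen-4-one
Product: 15 5-(benzyloxy)-2-ethynyl-7-methoxy-4H-chromen-4-one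
Conditions: Bu4NF, AcOH, THF, −20 to 0 °C
Reagents that add atoms: none
Why: Protodesilylation of an alkynylsilane by fluoride; the acetic acid buffer keeps alkoxide and unbuffered fluoride away from the activated alkyne and the pyranone.

Step 10
Reactants: 6 tert-butyl[(3,4-dimethoxyfuran-2-yl)oxy]dimethylsilane; 15 5-(benzyloxy)-2-ethynyl-7-methoxy-4H-chromen-4-one
Product: 17 5-(benzyloxy)-2-{2-[(tert-butyldimethylsilyl)oxy]-5-hydroxy-3,4-dimethoxyphenyl}-7-methoxy-4H-chromen-4-one, via oxanorbornadiene 16 (not isolated)
Conditions: 6 (2 equiv), PhMe, 100 °C, sealed tube, Ar; then SiO2, CH2Cl2, 25 °C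
Reagents that add atoms: none
Why: Proposed new method: the very electron-rich diene 6 adds across the alkyne of 15, whose terminal carbon is the remote electrophilic end of the chromone acceptor system, so the bond from furan C5 to that carbon (C5'–C6') should lead and the bond from the silyloxy carbon to the inner alkyne carbon (C1'–C2') follow, giving 7-oxanorbornadiene 16. The bridgehead silyloxy group then pushes open its own C–O bridge bond to a silyloxy-stabilised cation and an alkoxide, and loss of the other bridgehead proton with protonation on oxygen aromatises the ring to the hydroquinone monosilyl ether 17. The closest known reaction type is the Diels–Alder addition and ring opening of 2-silyloxy- and 2-alkoxyfurans with acetylenedicarboxylates, propiolates and ynones to give hydroquinone monoethers; new here is an alkyne activated only through the pyranone double bond. Ring B is closed as a six-membered carbocycle by an intermolecular [4+2] cycloaddition that makes both ring bonds in one operation, not by cyclisation of a preformed chain. Compound 17 has no stereocentre; the two bridgehead centres of 16 are fixed relative to each other by the bicycle, form as a racemate and disappear on aromatisation. The step needs chemoselectivity for the alkyne over C2=C3 of the pyranone, which the substrate secures because the terminal alkyne is unhindered whereas addition to the trisubstituted C2=C3 would create a quaternary centre and gain no aromatic ring. Regioselectivity is not needed, since either orientation gives 18 after step 11. After the first C–C bond, ring closure has to outrun proton loss from furan C5, which would give an open alkenylfuran.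

Step 11
Reactants: 17 5-(benzyloxy)-2-{2-[(tert-butyldimethylsilyl)oxy]-5-hydroxy-3,4-dimethoxyphenyl}-7-methoxy-4H-chromen-4-one
Product: 18 5-(benzyloxy)-2-(2,5-dihydroxy-3,4-dimethoxyphenyl)-7-methoxy-4H-chromen-4-one
Conditions: Bu4NF, AcOH, THF, 0 °C, Ar
Reagents that add atoms: none
Why: Fluoride cleavage of an aryl silyl ether; buffering with acetic acid and exclusion of air keep the hydroquinone from forming its easily oxidised dianion.

Step 12
Reactants: 18 5-(benzyloxy)-2-(2,5-dihydroxy-3,4-dimethoxyphenyl)-7-methoxy-4H-chromen-4-one
Product: 19 2-(2,5-dihydroxy-3,4-dimethoxyphenyl)-5-hydroxy-7-methoxy-4H-chromen-4-one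
Conditions: H2 (1 atm), 10% Pd/C, EtOAc–MeOH, 25 °C; filtration under Ar
Reagents that add atoms: none
Why: Hydrogenolysis of the benzylic C–O bond on palladium; at one atmosphere and room temperature the chromone double bond and the aryl methyl ethers should remain untouched.

## Compound list

1 | methyl glycolate | COC(=O)CO | starting material
2 | methoxyacetyl chloride | COCC(Cl)=O | starting material
3 | methyl 2-[(methoxyacetyl)oxy]acetate | COCC(=O)OCC(=O)OC | intermediate
4 | 4-hydroxy-3-methoxyfuran-2(5H)-one | COC1=C(O)COC1=O | intermediate
5 | 3,4-dimethoxyfuran-2(5H)-one | COC1=C(OC)COC1=O | intermediate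
6 | tert-butyl[(3,4-dimethoxyfuran-2-yl)oxy]dimethylsilane | COc1coc(O[Si](C)(C)C(C)(C)C)c1OC | intermediate
7 | 1-(2,6-dihydroxy-4-methoxyphenyl)ethan-1-one (2',6'-dihydroxy-4'-methoxyacetophenone) | CC(=O)c1c(O)cc(OC)cc1O | starting material
8 | 1-[2-(benzyloxy)-6-hydroxy-4-methoxyphenyl]ethan-1-one | CC(=O)c1c(O)cc(OC)cc1OCc1ccccc1 | intermediate
9 | (2E)-1-[2-(benzyloxy)-6-hydroxy-4-methoxyphenyl]-3-(dimethylamino)prop-2-en-1-one | CN(C)/C=C/C(=O)c1c(O)cc(OC)cc1OCc1ccccc1 | intermediate
10 | 5-(benzyloxy)-7-methoxy-4H-chromen-4-one | COc1cc(OCc2ccccc2)c2c(=O)ccoc2c1 | intermediate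
11 | bis[5-(benzyloxy)-7-methoxy-4-oxo-4H-chromen-2-yl]zinc (as its MgCl2/LiCl complex) | COc1cc(OCc2ccccc2)c2c(=O)cc([Zn]c3cc(=O)c4c(OCc5ccccc5)cc(OC)cc4o3)oc2c1 | intermediate
12 | 5-(benzyloxy)-2-iodo-7-methoxy-4H-chromen-4-one | COc1cc(OCc2ccccc2)c2c(=O)cc(I)oc2c1 | intermediate
13 | ethynyl(trimethyl)silane | C#C[Si](C)(C)C | starting material
14 | 5-(benzyloxy)-7-methoxy-2-[(trimethylsilyl)ethynyl]-4H-chromen-4-one | COc1cc(OCc2ccccc2)c2c(=O)cc(C#C[Si](C)(C)C)oc2c1 | intermediate
15 | 5-(benzyloxy)-2-ethynyl-7-methoxy-4H-chromen-4-one | C#Cc1cc(=O)c2c(OCc3ccccc3)cc(OC)cc2o1 | intermediate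
16 | 5-(benzyloxy)-2-{1-[(tert-butyldimethylsilyl)oxy]-5,6-dimethoxy-7-oxabicyclo[2.2.1]hepta-2,5-dien-2-yl}-7-methoxy-4H-chromen-4-one (racemic) | COC1=C(OC)C2(O[Si](C)(C)C(C)(C)C)OC1C=C2c1cc(=O)c2c(OCc3ccccc3)cc(OC)cc2o1 | intermediate
17 | 5-(benzyloxy)-2-{2-[(tert-butyldimethylsilyl)oxy]-5-hydroxy-3,4-dimethoxyphenyl}-7-methoxy-4H-chromen-4-one | COc1cc(OCc2ccccc2)c2c(=O)cc(-c3cc(O)c(OC)c(OC)c3O[Si](C)(C)C(C)(C)C)oc2c1 | intermediate
18 | 5-(benzyloxy)-2-(2,5-dihydroxy-3,4-dimethoxyphenyl)-7-methoxy-4H-chromen-4-one | COc1cc(OCc2ccccc2)c2c(=O)cc(-c3cc(O)c(OC)c(OC)c3O)oc2c1 | intermediate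
19 | 2-(2,5-dihydroxy-3,4-dimethoxyphenyl)-5-hydroxy-7-methoxy-4H-chromen-4-one | COc1cc(O)c2c(=O)cc(-c3cc(O)c(OC)c(OC)c3O)oc2c1 | target

## Step count and least certain steps

Total step count: 12. Longest linear sequence: 8 steps (7 to 19, steps 5 to 12); the furan branch is 4 steps (1 to 6) before the convergence.

**Step 10 (key step, proposed new method).**
- What may go wrong: the alkyne is activated only through the pyranone double bond, so the cycloaddition may fail to start before the silyloxyfuran desilylates or decomposes thermally. Alternatively the first C–C bond may form and the intermediate may lose a proton from furan C5 instead of closing, which amounts to alkenylation of the furan without ring B.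
- Fallback (known chemistry, sets out from 6 and 8, comes back at 19):
  - Furan 6 is combined with methyl propiolate (PhMe, 80 °C), a dienophile of the class for which cycloaddition and opening are established, to give methyl 2-[(tert-butyldimethylsilyl)oxy]-5-hydroxy-3,4-dimethoxybenzoate F1.
  - BnBr, K2CO3 and CsF in DMF turn both oxygens into benzyl ethers, giving methyl 2,5-bis(benzyloxy)-3,4-dimethoxybenzoate F2.
  - Claisen condensation of F2 with the dianion of acetophenone 8 (LiN(SiMe3)2, THF) gives 1-[2-(benzyloxy)-6-hydroxy-4-methoxyphenyl]-3-[2,5-bis(benzyloxy)-3,4-dimethoxyphenyl]propane-1,3-dione F3.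
  - Acid-catalysed cyclodehydration (TsOH, PhMe, 80 °C) gives 5-(benzyloxy)-2-[2,5-bis(benzyloxy)-3,4-dimethoxyphenyl]-7-methoxy-4H-chromen-4-one F4.
  - Hydrogenolysis (H2, Pd/C) of the three benzyl ethers gives 19.

**Step 7.**
- What may go wrong: zincation at C3 next to the carbonyl instead of C2, since the site selectivity of zinc amide bases on chromones depends on the Lewis acid present, or ring opening of a C3-metalated species to an ynone phenoxide.
- Fallback (sets out from 10 and 13, comes back at 14): copper-catalysed conjugate alkynylation of the benzopyrylium ion formed from 10 and Me3SiOTf (CuI cat., i-Pr2NEt, CH2Cl2) with 13 gives {[5-(benzyloxy)-7-methoxy-2-[(trimethylsilyl)ethynyl]-2H-chromen-4-yl]oxy}trimethylsilane F5. Hydrolysis on work-up gives 5-(benzyloxy)-7-methoxy-2-[(trimethylsilyl)ethynyl]-2,3-dihydro-4H-chromen-4-one F6. Dehydrogenation with DDQ in dioxane at reflux restores the pyranone double bond and gives 14.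

**Step 2.**
- What may go wrong: deprotonation at the glycolate carbon followed by acyl migration from oxygen to carbon (Chan-type rearrangement), or intermolecular Claisen condensation, in place of the ring closure.
- Fallback (sets out from 2, comes back at 4): methanolysis of 2 (MeOH, pyridine) gives methyl methoxyacetate F7. Its lithium enolate (LiN(i-Pr)2, THF, −78 °C) is C-acylated with chloroacetyl chloride to methyl 4-chloro-2-methoxy-3-oxobutanoate F8. Heating F8 neat at about 140 °C closes the lactone by attack of the ester carbonyl oxygen on the chloromethyl carbon and loss of chloromethane, the classical route to 3-substituted tetronic acids, giving 4.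

**Step 9.**
- What may go wrong: conjugate addition of fluoride, acetate or adventitious hydroxide to the freed, strongly activated alkyne, or oligomerisation of the terminal alkyne on concentration.
- Fallback (sets out from 12, comes back at 15): Stille coupling of 12 with tributyl(ethynyl)stannane (Pd(PPh3)4, PhMe, 80 °C) gives 15 directly under neutral conditions, with no silyl group to remove.

**Step 12.**
- What may go wrong: saturation of the C2–C3 double bond on prolonged exposure, slow cleavage of the peri benzyl ether, or air oxidation of the hydroquinone during filtration of the catalyst.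
- Fallback (sets out from 18, comes back at 19): BCl3 in CH2Cl2 at −78 °C cleaves the 5-benzyl ether by chelation to the C4 carbonyl, without hydrogen or metal, and an acidic aqueous work-up releases 19.

## Further compounds

F1 | step 10 | methyl 2-[(tert-butyldimethylsilyl)oxy]-5-hydroxy-3,4-dimethoxybenzoate | COC(=O)c1cc(O)c(OC)c(OC)c1O[Si](C)(C)C(C)(C)C
F2 | step 10 | methyl 2,5-bis(benzyloxy)-3,4-dimethoxybenzoate | COC(=O)c1cc(OCc2ccccc2)c(OC)c(OC)c1OCc1ccccc1
F3 | step 10 | 1-[2-(benzyloxy)-6-hydroxy-4-methoxyphenyl]-3-[2,5-bis(benzyloxy)-3,4-dimethoxyphenyl]propane-1,3-dione | COc1cc(O)c(C(=O)CC(=O)c2cc(OCc3ccccc3)c(OC)c(OC)c2OCc2ccccc2)c(OCc2ccccc2)c1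
F4 | step 10 | 5-(benzyloxy)-2-[2,5-bis(benzyloxy)-3,4-dimethoxyphenyl]-7-methoxy-4H-chromen-4-one | COc1cc(OCc2ccccc2)c2c(=O)cc(-c3cc(OCc4ccccc4)c(OC)c(OC)c3OCc3ccccc3)oc2c1
F5 | step 7 | {[5-(benzyloxy)-7-methoxy-2-[(trimethylsilyl)ethynyl]-2H-chromen-4-yl]oxy}trimethylsilane (racemic) | COc1cc(OCc2ccccc2)c2C(O[Si](C)(C)C)=CC(C#C[Si](C)(C)C)Oc2c1
F6 | step 7 | 5-(benzyloxy)-7-methoxy-2-[(trimethylsilyl)ethynyl]-2,3-dihydro-4H-chromen-4-one (racemic) | COc1cc(OCc2ccccc2)c2C(=O)CC(C#C[Si](C)(C)C)Oc2c1
F7 | step 2 | methyl methoxyacetate | COCC(=O)OC
F8 | step 2 | methyl 4-chloro-2-methoxy-3-oxobutanoate (racemic) | COC(C(=O)CCl)C(=O)OC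
F0 | step 9 | none | none
F0 | step 12 | none | none
A1 | alternative 1 | 5,7-dimethoxy-2-(2,3,4,5-tetramethoxyphenyl)-4H-chromen-4-one | COc1cc(OC)c2c(=O)cc(-c3cc(OC)c(OC)c(OC)c3OC)oc2c1
A2 | alternative 1 | (2Z)-3-(3,5-dimethoxyphenoxy)-3-(2,3,4,5-tetramethoxyphenyl)prop-2-enoic acid | COc1cc(OC)cc(O/C(=C\C(=O)O)c2cc(OC)c(OC)c(OC)c2OC)c1
A3 | alternative 2 | 2-[2,5-bis(benzyloxy)-3,4-dimethoxyphenyl]-5,7-dimethoxy-4H-chromen-4-one | COc1cc(OC)c2c(=O)cc(-c3cc(OCc4ccccc4)c(OC)c(OC)c3OCc3ccccc3)oc2c1
A4 | alternative 2 | 3-[2,5-bis(benzyloxy)-3,4-dimethoxyphenyl]prop-2-ynoic acid | OC(=O)C#Cc1cc(OCc2ccccc2)c(OC)c(OC)c1OCc1ccccc1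
A5 | alternative 2 | 3,5-dimethoxy-2-(trimethylsilyl)phenyl trifluoromethanesulfonate | COc1cc(OC)c([Si](C)(C)C)c(OS(=O)(=O)C(F)(F)F)c1
A6 | alternative 3 | 5-(benzyloxy)-2-(2,5-dihydroxy-3,4-dimethoxyphenyl)-7-methoxy-4H-chromen-4-one | COc1cc(OCc2ccccc2)c2c(=O)cc(-c3cc(O)c(OC)c(OC)c3O)oc2c1
A7 | alternative 3 | 4-{(E)-2-[5-(benzyloxy)-7-methoxy-4-oxo-4H-chromen-2-yl]ethenyl}-4-hydroxy-2,3-dimethoxycyclobut-2-en-1-one (racemic) | COC1=C(OC)C(O)(/C=C/c2cc(=O)c3c(OCc4ccccc4)cc(OC)cc3o2)C1=O
A8 | alternative 3 | 3,4-dimethoxycyclobut-3-ene-1,2-dione | COC1=C(OC)C(=O)C1=O
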